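**Plan**
- Retrosynthetic cuts, in order: the two O–benzyl bonds on ring B; the ring A bond between the butyryl-bearing carbon C1 and the hydroxylated carbon C6 next to the bridge carbon C5; the chain C4–C5 bond; the chain C2–CH2(ring B) bond.
- The ring cut is possible because ring A (butyryl at C1, OH at C2, C4 and C6, methyl at C3, bridge CH2 at C5) is the aromatic enol of a 2-acylcyclohexane-1,3,5-trione, i.e. a folded 3,5,7-trioxodecanoate with the methyl on chain C4 and the ring B benzyl group on chain C2.
- Forward: ring B is elaborated from 2-methylphloroglucinol to a benzylic bromide, which alkylates methyl 3-oxopentanoate. The chain is then extended at C4 with a ketal-masked 3-oxohexanoyl unit and unmasked.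
- Ring A is closed by Claisen cyclisation with all six substituents already in place; hydrogenolysis of the two benzyl ethers ends the route.
- Stereochemistry: the target has no stereocentre; the CH centres of the open chain are labile and become sp2 on aromatisation.

Key step: step 12

Assumption: the target is achiral, so the open-chain intermediates 12, 17 and 18 are carried as mixtures of stereoisomers and enol tautomers and are drawn in the keto form without configuration.

**Step 1**
Reactants: 1 2-methylphloroglucinol; 2 butanoyl chloride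
Product: 3 1-(2,4,6-trihydroxy-3-methylphenyl)butan-1-one
Conditions: AlCl3 (4 equiv), CH2Cl2/PhNO2, 0 → 50 °C; ice/HCl
Reagents that add atoms: none
Why: Friedel–Crafts C-acylation at one of the two equivalent free ring positions should stop after one acyl group, because the new carbonyl deactivates the ring.

**Step 2**
Reactants: 3 1-(2,4,6-trihydroxy-3-methylphenyl)butan-1-one
Product: 4 1-(2,6-dihydroxy-4-methoxy-3-methylphenyl)butan-1-one (aspidinol)
Conditions: Me2SO4 (1.0 equiv), K2CO3 (1.05 equiv), acetone, reflux
Reagents that add atoms: dimethyl sulfate COS(=O)(=O)OC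
Why: Williamson O-methylation with one equivalent should select the 4-OH, which is the most acidic hydroxyl and the only one not hydrogen-bonded to the ketone.

**Step 3**
Reactants: 4 1-(2,6-dihydroxy-4-methoxy-3-methylphenyl)butan-1-one
Product: 6 3-butanoyl-2,4-dihydroxy-6-methoxy-5-methylbenzaldehyde, via α-chloro ether 5 (not isolated)
Conditions: Cl2CHOMe, TiCl4, CH2Cl2, 0 °C → rt; then H2O
Reagents that add atoms: dichloromethyl methyl ether COC(Cl)Cl; water O
Why: Rieche formylation should attack the single free ring position, which is activated by three oxygen substituents and directed by the titanium phenoxide, and it avoids the chromone formation that Vilsmeier conditions can cause with 2-hydroxyaryl ketones.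

**Step 4**
Reactants: 6 3-butanoyl-2,4-dihydroxy-6-methoxy-5-methylbenzaldehyde
Product: 7 2,4-bis(benzyloxy)-3-butanoyl-6-methoxy-5-methylbenzaldehyde
Conditions: BnBr (2.5 equiv), K2CO3, DMF, 60 °C
Reagents that add atoms: benzyl bromide BrCc1ccccc1
Why: Williamson etherification under carbonate/DMF heating should alkylate both chelated phenols on oxygen, since no aromatic CH remains for C-benzylation.

**Step 5**
Reactants: 7 2,4-bis(benzyloxy)-3-butanoyl-6-methoxy-5-methylbenzaldehyde
Product: 8 1-[2,6-bis(benzyloxy)-3-(hydroxymethyl)-4-methoxy-5-methylphenyl]butan-1-one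
Conditions: NaBH4 (0.5 equiv), THF/MeOH, −10 → 0 °C
Reagents that add atoms: none
Why: borohydride reduction should take the aldehyde selectively, because the aryl ketone is twisted out of conjugation and shielded by two ortho benzyloxy groups.

**Step 6**
Reactants: 8 1-[2,6-bis(benzyloxy)-3-(hydroxymethyl)-4-methoxy-5-methylphenyl]butan-1-one
Product: 9 1-[2,6-bis(benzyloxy)-3-(bromomethyl)-4-methoxy-5-methylphenyl]butan-1-one
Conditions: CBr4, PPh3, CH2Cl2, 0 °C; used without storage
Reagents that add atoms: carbon tetrabromide BrC(Br)(Br)Br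
Why: the Appel reaction converts the electron-rich benzylic alcohol to the bromide under neutral conditions that spare the benzyl ethers.

**Step 7**
Reactants: 10 methyl 3-oxopentanoate (1.5 equiv); 9 1-[2,6-bis(benzyloxy)-3-(bromomethyl)-4-methoxy-5-methylphenyl]butan-1-one
Product: 12 methyl 2-{[2,4-bis(benzyloxy)-3-butanoyl-6-methoxy-5-methylphenyl]methyl}-3-oxopentanoate, via keto ester sodium enolate 11 (not isolated)
Conditions: NaH (1.4 equiv), THF, 0 °C; then 9, 0 °C → rt
Reagents that add atoms: none
Why: C-alkylation of a β-keto ester enolate by a reactive benzylic bromide should give the C2-benzylated product, with excess enolate suppressing dialkylation and the much less acidic ring B ketone left untouched.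

**Step 8**
Reactants: 13 methyl 3-oxohexanoate
Product: 14 methyl 2-(2-propyl-1,3-dioxolan-2-yl)acetate
Conditions: HOCH2CH2OH, p-TsOH (cat.), toluene, Dean–Stark reflux
Reagents that add atoms: ethane-1,2-diol OCCO
Why: acid-catalysed ketalisation with removal of water protects the ketone of the β-keto ester and removes the acidity of its CH2 group.

**Step 9**
Reactants: 14 methyl 2-(2-propyl-1,3-dioxolan-2-yl)acetate
Product: 15 N-methoxy-N-methyl-2-(2-propyl-1,3-dioxolan-2-yl)acetamide
Conditions: MeNH(OMe)·HCl, i-PrMgCl, THF, −20 → 0 °C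
Reagents that add atoms: N,O-dimethylhydroxylamine hydrochloride CNOC.Cl
Why: aminolysis of the ester by the magnesium amide formed in the flask gives the Weinreb amide, an acyl donor that stops cleanly at the ketone stage.

**Step 10**
Reactants: 12 methyl 2-{[2,4-bis(benzyloxy)-3-butanoyl-6-methoxy-5-methylphenyl]methyl}-3-oxopentanoate; 15 N-methoxy-N-methyl-2-(2-propyl-1,3-dioxolan-2-yl)acetamide
Product: 17 methyl 2-{[2,4-bis(benzyloxy)-3-butanoyl-6-methoxy-5-methylphenyl]methyl}-4-methyl-3,5-dioxo-6-(2-propyl-1,3-dioxolan-2-yl)hexanoate, via trilithium trienolate 16 (not isolated)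
Conditions: LDA (3.3 equiv), THF, −78 → 0 °C; then 15 (1.0 equiv), −78 → −20 °C; aq. NH4Cl
Reagents that add atoms: none
Why: γ-acylation of a β-keto ester dianion with a Weinreb amide should occur at chain C4, the most basic carbanion, while the third equivalent of base holds the ring B ketone as its hindered, less nucleophilic enolate and the chelated tetrahedral adduct prevents over-reaction.

**Step 11**
Reactants: 17 methyl 2-{[2,4-bis(benzyloxy)-3-butanoyl-6-methoxy-5-methylphenyl]methyl}-4-methyl-3,5-dioxo-6-(2-propyl-1,3-dioxolan-2-yl)hexanoate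
Product: 18 methyl 2-{[2,4-bis(benzyloxy)-3-butanoyl-6-methoxy-5-methylphenyl]methyl}-4-methyl-3,5,7-trioxodecanoate
Conditions: 1 M HCl, THF, 0 °C → rt, short contact; used crude
Reagents that add atoms: water O
Why: acid-catalysed hydrolysis of a dioxolane β to a ketone is fast under mild conditions, so a brief, cold treatment should free the C7 ketone before the triketone can cyclodehydrate.

**Step 12**
Reactants: 18 methyl 2-{[2,4-bis(benzyloxy)-3-butanoyl-6-methoxy-5-methylphenyl]methyl}-4-methyl-3,5,7-trioxodecanoate
Product: 20 1-[3-{[2,4-bis(benzyloxy)-3-butanoyl-6-methoxy-5-methylphenyl]methyl}-2,4,6-trihydroxy-5-methylphenyl]butan-1-one, via cyclohexane-1,3,5-trione tautomer 19 (not isolated)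
Conditions: Mg(OMe)2 (5 equiv), MeOH, rt → reflux; then cold 1 M HCl
Reagents that add atoms: none
Why: Magnesium methoxide should turn 18 into a chelated polyenolate in which the C6 carbon, flanked by the C5 and C7 carbonyls, attacks the C1 ester carbonyl held close by magnesium bridging the C7 oxygen and the ester oxygen; loss of methoxide gives trione 19, which enolises irreversibly to the aromatic ring. The closest known reaction type is the base- or magnesium-mediated Claisen (Dieckmann-type) cyclisation of 3,5,7-triketo esters to acylphloroglucinols. The single ring formed, ring A, closes in a 6-exo-trig mode through the new C1–C6 bond. No stereocentre is created, since chain C2 and C4 both end as aromatic carbons. The closure has to win over the C2-to-C7 aldol, the C8-to-C3 aldol and O-acylation to a 2-pyranone. The C2 substituent keeps the first aldol adduct from aromatising so that it reverts, the substituents on C2 and C4 shield the C3 carbonyl, and magnesium chelation favours C- over O-acylation.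

**Step 13**
Reactants: 20 1-[3-{[2,4-bis(benzyloxy)-3-butanoyl-6-methoxy-5-methylphenyl]methyl}-2,4,6-trihydroxy-5-methylphenyl]butan-1-one
Product: 21 margaspidin
Conditions: H2 (1 atm), 10% Pd/C, EtOAc/MeOH, rt
Reagents that add atoms: none
Why: hydrogenolysis should cleave the two aryl benzyl ethers under neutral conditions that leave the chelated aryl ketones and the diarylmethane bridge intact.

**Compound list**
1 | 2-methylphloroglucinol | Cc1c(O)cc(O)cc1O | starting material
2 | butanoyl chloride | CCCC(=O)Cl | starting material
3 | 1-(2,4,6-trihydroxy-3-methylphenyl)butan-1-one | CCCC(=O)c1c(O)cc(O)c(C)c1O | intermediate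
4 | 1-(2,6-dihydroxy-4-methoxy-3-methylphenyl)butan-1-one (aspidinol) | CCCC(=O)c1c(O)cc(OC)c(C)c1O | intermediate
5 | 1-{3-[chloro(methoxy)methyl]-2,6-dihydroxy-4-methoxy-5-methylphenyl}butan-1-one (racemic, not isolated) | CCCC(=O)c1c(O)c(C(Cl)OC)c(OC)c(C)c1O | intermediate
6 | 3-butanoyl-2,4-dihydroxy-6-methoxy-5-methylbenzaldehyde | CCCC(=O)c1c(O)c(C=O)c(OC)c(C)c1O | intermediate
7 | 2,4-bis(benzyloxy)-3-butanoyl-6-methoxy-5-methylbenzaldehyde | CCCC(=O)c1c(OCc2ccccc2)c(C=O)c(OC)c(C)c1OCc1ccccc1 | intermediate
8 | 1-[2,6-bis(benzyloxy)-3-(hydroxymethyl)-4-methoxy-5-methylphenyl]butan-1-one | CCCC(=O)c1c(OCc2ccccc2)c(CO)c(OC)c(C)c1OCc1ccccc1 | intermediate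
9 | 1-[2,6-bis(benzyloxy)-3-(bromomethyl)-4-methoxy-5-methylphenyl]butan-1-one | CCCC(=O)c1c(OCc2ccccc2)c(CBr)c(OC)c(C)c1OCc1ccccc1 | intermediate
10 | methyl 3-oxopentanoate | CCC(=O)CC(=O)OC | starting material
11 | sodium enolate of methyl 3-oxopentanoate (not isolated) | [Na+].CCC([O-])=CC(=O)OC | intermediate
12 | methyl 2-{[2,4-bis(benzyloxy)-3-butanoyl-6-methoxy-5-methylphenyl]methyl}-3-oxopentanoate (racemic) | CCC(=O)C(Cc1c(OCc2ccccc2)c(C(=O)CCC)c(OCc2ccccc2)c(C)c1OC)C(=O)OC | intermediate
13 | methyl 3-oxohexanoate | CCCC(=O)CC(=O)OC | starting material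
14 | methyl 2-(2-propyl-1,3-dioxolan-2-yl)acetate | CCCC1(CC(=O)OC)OCCO1 | intermediate
15 | N-methoxy-N-methyl-2-(2-propyl-1,3-dioxolan-2-yl)acetamide | CCCC1(CC(=O)N(C)OC)OCCO1 | intermediate
16 | trilithium trienolate of 12 (ester/ketone dienolate plus ring B ketone enolate, enolate geometry undefined, not isolated) | [Li+].[Li+].[Li+].CC=C([O-])C(Cc1c(OCc2ccccc2)c(C([O-])=CCC)c(OCc2ccccc2)c(C)c1OC)=C([O-])OC | intermediate
17 | methyl 2-{[2,4-bis(benzyloxy)-3-butanoyl-6-methoxy-5-methylphenyl]methyl}-4-methyl-3,5-dioxo-6-(2-propyl-1,3-dioxolan-2-yl)hexanoate (stereoisomer mixture) | CCCC1(CC(=O)C(C)C(=O)C(Cc2c(OCc3ccccc3)c(C(=O)CCC)c(OCc3ccccc3)c(C)c2OC)C(=O)OC)OCCO1 | intermediate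
18 | methyl 2-{[2,4-bis(benzyloxy)-3-butanoyl-6-methoxy-5-methylphenyl]methyl}-4-methyl-3,5,7-trioxodecanoate (stereoisomer and enol mixture) | CCCC(=O)CC(=O)C(C)C(=O)C(Cc1c(OCc2ccccc2)c(C(=O)CCC)c(OCc2ccccc2)c(C)c1OC)C(=O)OC | intermediate
19 | 2-{[2,4-bis(benzyloxy)-3-butanoyl-6-methoxy-5-methylphenyl]methyl}-6-butanoyl-4-methylcyclohexane-1,3,5-trione (not isolated) | CCCC(=O)C1C(=O)C(C)C(=O)C(Cc2c(OCc3ccccc3)c(C(=O)CCC)c(OCc3ccccc3)c(C)c2OC)C1=O | intermediate
20 | 1-[3-{[2,4-bis(benzyloxy)-3-butanoyl-6-methoxy-5-methylphenyl]methyl}-2,4,6-trihydroxy-5-methylphenyl]butan-1-one | CCCC(=O)c1c(O)c(C)c(O)c(Cc2c(OCc3ccccc3)c(C(=O)CCC)c(OCc3ccccc3)c(C)c2OC)c1O | intermediate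
21 | margaspidin, 1-{3-[(3-butanoyl-2,4-dihydroxy-6-methoxy-5-methylphenyl)methyl]-2,4,6-trihydroxy-5-methylphenyl}butan-1-one | CCCC(=O)c1c(O)c(C)c(O)c(Cc2c(O)c(C(=O)CCC)c(O)c(C)c2OC)c1O | target

**Step count**
Total: 13 steps. Longest linear sequence: 11 steps (steps 1–7 and 10–13); steps 8–9 form a two-step side branch.

**Steps most likely to fail**

Step 10. The ring B ketone enolate may compete with the C4 carbanion for the acyl donor, incomplete enolisation may allow carbanion addition to the ring B carbonyl, or proton transfer from the amide may quench the dianion. The fallback assembles the chain before ring B is attached, so that no aryl ketone meets LDA. It sets out from 10, using 15 and aldehyde 7. Compound 10 is converted (NaH, then n-BuLi, THF, 0 °C) into the sodium lithium dianion of methyl 3-oxopentanoate F1, which is acylated with 15 to give methyl 4-methyl-3,5-dioxo-6-(2-propyl-1,3-dioxolan-2-yl)hexanoate F2. Knoevenagel condensation of F2 with 7 (piperidinium acetate or L-proline) can take place only at C2, because C4 carries a single hydrogen, and gives methyl 2-{[2,4-bis(benzyloxy)-3-butanoyl-6-methoxy-5-methylphenyl]methylidene}-4-methyl-3,5-dioxo-6-(2-propyl-1,3-dioxolan-2-yl)hexanoate F3. Conjugate reduction of F3 in the same flask with Hantzsch ester returns to the route at 17; steps 5–7 are then not needed.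

Step 12. Methoxide may cleave the 1,3-dicarbonyl chain by retro-Claisen reaction, or the chain may close through a competing aldol or lactonisation mode. The fallback forms the methylene bridge on a finished ring A instead. It sets out from ketone 3 (step 1) and benzylic alcohol 8 (step 5): acid-catalysed Friedel–Crafts benzylation (cat. p-TsOH, dioxane, mild warming) at the single free ring position of 3 returns to the route at 20. This fallback makes no new compound (F0).

Step 11. Under acid the freed 1,3,5-triketone may cyclodehydrate to a 4-pyranone, or the enol may lactonise, before 18 can be used. The fallback omits the ketal. It sets out from 12, which is converted to trienolate 16 as in step 10; 13 is deprotonated separately (LDA, 1 equiv) to the lithium enolate of methyl 3-oxohexanoate F4, whose ketone is protected as the enolate. Acylation of 16 with F4 and a buffered quench (pH 5–6) returns to the route at 18 without any acid step.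

**Further compounds**
F1 | step 10 | sodium lithium dianion of methyl 3-oxopentanoate | [Na+].[Li+].CC=C([O-])C=C([O-])OC
F2 | step 10 | methyl 4-methyl-3,5-dioxo-6-(2-propyl-1,3-dioxolan-2-yl)hexanoate | CCCC1(CC(=O)C(C)C(=O)CC(=O)OC)OCCO1
F3 | step 10 | methyl 2-{[2,4-bis(benzyloxy)-3-butanoyl-6-methoxy-5-methylphenyl]methylidene}-4-methyl-3,5-dioxo-6-(2-propyl-1,3-dioxolan-2-yl)hexanoate (alkene geometry undefined) | CCCC1(CC(=O)C(C)C(=O)C(=Cc2c(OCc3ccccc3)c(C(=O)CCC)c(OCc3ccccc3)c(C)c2OC)C(=O)OC)OCCO1
F0 | step 12 | none | none
F4 | step 11 | lithium enolate of methyl 3-oxohexanoate | [Li+].CCCC([O-])=CC(=O)OC
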